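**Plan**

Numbering used throughout: O1, C2(=O), C3(Me), C4(=O), C5(OH)(CH2OH), C6, C7(Me)=C8, C9(Me), C10, C11(=CH2), C12=C13(Me), C14(Et). Retrosynthetic cuts, in order: C10–C11 (ring closure), O1–C2 (ester), C3–C4 (aldol), C6–C7 (epoxide opening).
Enabling feature: C10 is an unfunctionalised primary CH2 and C11 is C2 of the C11(=CH2)–C12=C13 diene. This is the one bond of the 14-membered ring that an alkylzinc/2-bromo-1,3-diene coupling makes without creating a stereocentre. It lies between the two Z-trisubstituted alkenes C7=C8 and C12=C13, which are set beforehand and fold the chain.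
Forward: bromodienol C11–C14 from 2-bromoacrolein; alkenyl iodide C7–C10 from the (S)-Roche ester; epoxide carrying C5, C6 and both CH2O arms from 2-methylidenepropane-1,3-diol. Then C6–C7 union, C2–C3 by aldol, esterification, closure of the 14-membered ring at C10–C11, C4 oxidation and deprotection.
Stereochemistry: C9 from the Roche ester, C5 from Sharpless epoxidation, C14 from catalytic asymmetric ethylation, C3 from an Evans syn-aldol (the C4 carbinol is later oxidised), 7Z from Stork–Zhao olefination, 12Z from Still–Gennari olefination.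

Key step: step 20

Remark: C3 sits between two carbonyl groups and is configurationally labile; it is set as (3R) in step 16 and the steps after the C4 oxidation are run without base.

**Route**

Step 1
Reactants: 1 2-bromoprop-2-enal (2-bromoacrolein); 2 methyl 2-[bis(2,2,2-trifluoroethoxy)phosphoryl]propanoate
Product: 3 methyl (2Z)-4-bromo-2-methylpenta-2,4-dienoate
Conditions: KN(SiMe3)2, 18-crown-6, THF, −78 °C
Reagents that add atoms: none
Why: Still–Gennari olefination: the electron-poor phosphonate with a dissociated potassium counter-ion eliminates from the kinetic adduct, so the C12=C13 alkene should form Z (ester cis to the bromovinyl group), and the stabilised anion should add 1,2 to the enal.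

Step 2
Reactants: 3 methyl (2Z)-4-bromo-2-methylpenta-2,4-dienoate
Product: 4 (2Z)-4-bromo-2-methylpenta-2,4-dien-1-ol
Conditions: i-Bu2AlH (2.2 equiv), CH2Cl2, −78 °C; aqueous potassium sodium tartrate
Reagents that add atoms: none
Why: Hydride reduction of the conjugated ester to the allylic alcohol at low temperature should leave the alkenyl bromide and the alkene geometry untouched.

Step 3
Reactants: 4 (2Z)-4-bromo-2-methylpenta-2,4-dien-1-ol
Product: 5 (2Z)-4-bromo-2-methylpenta-2,4-dienal
Conditions: MnO2, CH2Cl2, rt, dark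
Reagents that add atoms: none
Why: Allylic oxidation with MnO2 is neutral and heterogeneous, which should keep the Z-enal from isomerising.

Step 4
Reactants: 5 (2Z)-4-bromo-2-methylpenta-2,4-dienal
Product: 6 (3S,4Z)-6-bromo-4-methylhepta-4,6-dien-3-ol
Conditions: Et2Zn, (−)-MIB [(2S)-3-exo-morpholinoisoborneol, 5 mol%], toluene/hexane, 0 °C
Reagents that add atoms: diethylzinc, CC[Zn]CC
Why: Amino-alcohol-catalysed enantioselective 1,2-addition of diethylzinc to an α-branched enal: the (−)-MIB–zinc complex should deliver ethyl to the Si face and set C14 as S.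

Step 5
Reactants: 7 methyl (2S)-3-hydroxy-2-methylpropanoate ((S)-Roche ester)
Product: 8 methyl (2S)-3-[(tert-butyldimethylsilyl)oxy]-2-methylpropanoate
Conditions: TBSCl, imidazole, CH2Cl2, 0 °C → rt
Reagents that add atoms: tert-butyldimethylsilyl chloride, CC(C)(C)[Si](C)(C)Cl
Why: Routine silylation of the primary alcohol; the stereocentre (future C9) is not involved.

Step 6
Reactants: 8 methyl (2S)-3-[(tert-butyldimethylsilyl)oxy]-2-methylpropanoate
Product: 9 (2S)-3-[(tert-butyldimethylsilyl)oxy]-2-methylpropanal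
Conditions: i-Bu2AlH (1.05 equiv), CH2Cl2, −78 °C
Reagents that add atoms: none
Why: Partial ester reduction stops at the aluminium hemiacetal, which is stable at −78 °C, and the non-basic conditions should not epimerise the α-centre.

Step 7
Reactants: 9 (2S)-3-[(tert-butyldimethylsilyl)oxy]-2-methylpropanal
Product: 10 tert-butyl{[(2R,3Z)-4-iodo-2-methylpent-3-en-1-yl]oxy}dimethylsilane
Conditions: EtPPh3I, n-BuLi, THF; I2, −78 °C; NaN(SiMe3)2, −20 °C; then 9, −78 → −20 °C
Reagents that add atoms: ethyltriphenylphosphonium iodide, CC[P+](c1ccccc1)(c1ccccc1)c1ccccc1.[I-]; iodine, II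
Why: Stork–Zhao olefination: the α-iodo ylide reacts under kinetic control to give the Z-iodoalkene (iodine cis to the C9 chain), which fixes the C7=C8 geometry.

Step 8
Reactants: 11 2-methylidenepropane-1,3-diol
Product: 12 2-{[(4-methoxybenzyl)oxy]methyl}prop-2-en-1-ol
Conditions: NaH (1 equiv), PMBCl, Bu4NI (cat.), THF/DMF, 0 °C → rt, diol in excess
Reagents that add atoms: 4-methoxybenzyl chloride, COc1ccc(CCl)cc1
Why: Williamson etherification of one of two equivalent allylic hydroxyls; excess diol should favour the mono-ether.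

Step 9
Reactants: 12 2-{[(4-methoxybenzyl)oxy]methyl}prop-2-en-1-ol
Product: 13 [(2R)-2-{[(4-methoxybenzyl)oxy]methyl}oxiran-2-yl]methanol
Conditions: Ti(OiPr)4 (10 mol%), D-(−)-diethyl tartrate (12 mol%), t-BuOOH, 4 Å molecular sieves, CH2Cl2, −20 °C
Reagents that add atoms: tert-butyl hydroperoxide, CC(C)(C)OO
Why: Sharpless asymmetric epoxidation of a 2-substituted allylic alcohol: with D-(−)-diethyl tartrate the titanium tartrate complex should deliver oxygen to the face that gives the (R)-epoxide, which sets the future C5.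

Step 10
Reactants: 10 tert-butyl{[(2R,3Z)-4-iodo-2-methylpent-3-en-1-yl]oxy}dimethylsilane; 13 [(2R)-2-{[(4-methoxybenzyl)oxy]methyl}oxiran-2-yl]methanol
Product: 17 (2S,4Z,6R)-7-[(tert-butyldimethylsilyl)oxy]-2-{[(4-methoxybenzyl)oxy]methyl}-4,6-dimethylhept-4-ene-1,2-diol, via alkenyllithium 14 (not isolated), via alkenylmagnesium bromide 15 (not isolated), via bromomagnesium alkoxide 16 (not isolated)
Conditions: 10, t-BuLi (2.1 equiv), Et2O, −78 °C; MgBr2·OEt2, −78 → −30 °C; separately 13, MeMgBr (1.0 equiv), THF, 0 °C; combine, CuI (10 mol%), −30 → 0 °C; aqueous NH4Cl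
Reagents that add atoms: none
Why: Iodine–lithium exchange and transmetalation to magnesium go with retention of alkene geometry, and copper-catalysed SN2 opening of the 2,2-disubstituted epoxide occurs at its CH2 group, so C6–C7 forms while the quaternary C5 keeps its configuration with the epoxide oxygen as the tertiary hydroxyl.

Step 11
Reactants: 17 (2S,4Z,6R)-7-[(tert-butyldimethylsilyl)oxy]-2-{[(4-methoxybenzyl)oxy]methyl}-4,6-dimethylhept-4-ene-1,2-diol
Product: 18 (4R)-4-{(2Z,4R)-5-[(tert-butyldimethylsilyl)oxy]-2,4-dimethylpent-2-en-1-yl}-4-{[(4-methoxybenzyl)oxy]methyl}-2,2-dimethyl-1,3-dioxolane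
Conditions: Me2C(OMe)2, PPTS (cat.), CH2Cl2, rt
Reagents that add atoms: 2,2-dimethoxypropane, COC(C)(C)OC
Why: Acid-catalysed transacetalisation gives the five-membered isopropylidene acetal of the tertiary/primary 1,2-diol, masking both hydroxyls on the C5 unit at once.

Step 12
Reactants: 18 the acetonide silyl ether
Product: 19 (2R,3Z)-5-[(4R)-4-{[(4-methoxybenzyl)oxy]methyl}-2,2-dimethyl-1,3-dioxolan-4-yl]-2,4-dimethylpent-3-en-1-ol
Conditions: Bu4NF, THF, 0 °C → rt
Reagents that add atoms: none
Why: Fluoride cleaves the primary silyl ether; the acetal and the PMB ether are inert.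

Step 13
Reactants: 19 the primary alcohol
Product: 20 (4R)-4-[(2Z,4R)-5-iodo-2,4-dimethylpent-2-en-1-yl]-4-{[(4-methoxybenzyl)oxy]methyl}-2,2-dimethyl-1,3-dioxolane
Conditions: I2, PPh3, imidazole, CH2Cl2, 0 °C
Reagents that add atoms: iodine, II
Why: Appel-type iodination by SN2 displacement of the primary oxyphosphonium at C10; C9 is not involved and imidazole buffers the acetal.

Step 14
Reactants: 20 the iodide PMB ether
Product: 21 {(4R)-4-[(2Z,4R)-5-iodo-2,4-dimethylpent-2-en-1-yl]-2,2-dimethyl-1,3-dioxolan-4-yl}methanol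
Conditions: DDQ, CH2Cl2/pH 7 buffer, 0 °C
Reagents that add atoms: none
Why: Oxidative PMB cleavage by benzylic hydride abstraction; the buffer should prevent acid-catalysed migration of the acetonide onto the freed hydroxyl, which would scramble C5.

Step 15
Reactants: 21 the neopentyl alcohol
Product: 22 (4S)-4-[(2Z,4R)-5-iodo-2,4-dimethylpent-2-en-1-yl]-2,2-dimethyl-1,3-dioxolane-4-carbaldehyde
Conditions: Dess–Martin periodinane, NaHCO3, CH2Cl2, 0 °C → rt
Reagents that add atoms: none
Why: Dess–Martin oxidation gives an aldehyde without an α-hydrogen, so it cannot epimerise.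

Step 16
Reactants: 22 the aldehyde; 23 (4R)-4-benzyl-3-propanoyl-1,3-oxazolidin-2-one
Product: 25 (4R)-4-benzyl-3-[(2R,3R)-3-hydroxy-3-{(4S)-4-[(2Z,4R)-5-iodo-2,4-dimethylpent-2-en-1-yl]-2,2-dimethyl-1,3-dioxolan-4-yl}-2-methylpropanoyl]-1,3-oxazolidin-2-one, via (Z)-dibutylboron enolate 24 (not isolated)
Conditions: 23, Bu2BOTf, i-Pr2NEt, CH2Cl2, 0 °C; 22, −78 → 0 °C; pH 7 buffer, MeOH, H2O2
Reagents that add atoms: none
Why: Evans syn-aldol: the Z-boron enolate reacts through a Zimmerman–Traxler chair in which the (R)-benzyl auxiliary shields one enolate face, so C3 is set as R under reagent control and the C4 carbinol (syn, later oxidised) should form as one isomer.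

Step 17
Reactants: 25 the aldol adduct
Product: 26 the C4 triethylsilyl ether of 25
Conditions: Et3SiOTf, 2,6-lutidine, CH2Cl2, −78 → 0 °C
Reagents that add atoms: triethylsilyl triflate, CC[Si](CC)(CC)OS(=O)(=O)C(F)(F)F
Why: The silyl triflate protects the hindered secondary hydroxyl so that it is not acylated in step 19 and cannot quench the organozinc in step 20.

Step 18
Reactants: 26 the silylated imide
Product: 28 (2R,3R)-3-{(4S)-4-[(2Z,4R)-5-iodo-2,4-dimethylpent-2-en-1-yl]-2,2-dimethyl-1,3-dioxolan-4-yl}-2-methyl-3-[(triethylsilyl)oxy]propanoic acid, via peroxy acid 27 (not isolated)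
Conditions: LiOH, H2O2, THF/H2O, 0 °C; Na2SO3; dilute HCl to pH 4
Reagents that add atoms: hydrogen peroxide, OO
Why: Lithium hydroperoxide attacks the exocyclic imide carbonyl selectively, and sulfite reduction of the peroxy acid gives the acid without epimerising C3.

Step 19
Reactants: 28 the acid; 6 (3S,4Z)-6-bromo-4-methylhepta-4,6-dien-3-ol
Product: 30 (3S,4Z)-6-bromo-4-methylhepta-4,6-dien-3-yl ester of 28 (seco compound with C10–I and C11–Br), via mixed anhydride 29 (not isolated)
Conditions: 2,4,6-Cl3C6H2COCl, Et3N, THF, rt; then 6, DMAP, toluene, rt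
Reagents that add atoms: none
Why: Yamaguchi esterification: the acid is activated as the mixed anhydride and transferred by DMAP to the secondary allylic alcohol, so O1–C2 forms by acyl–oxygen bond formation with retention at C14.

Step 20
Reactants: 30 the seco iodide/bromodiene ester
Product: 32 14-membered lactone carrying C4–OSiEt3 and the C5 diol as acetonide [(3R,4R,5S,7Z,9S,12Z,14S), C11=CH2], via alkylzinc iodide 31 (not isolated)
Conditions: Zn dust (activated with BrCH2CH2Br and Me3SiCl), LiCl, THF, 40 °C; then addition over 10 h to PdCl2(dppf) (10 mol%) in THF/NMP, 55 °C, final concentration about 1 mM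
Reagents that add atoms: none
Why: Zinc should insert only into the primary C10–I bond (the alkenyl bromide, ester, silyl ether and acetal are inert to Zn/LiCl), giving a polar alkylzinc rather than a long-lived C10 radical, which could cyclise onto C8 and shift the vinyl group; zerovalent palladium then adds oxidatively to the C11–Br bond of the 2-bromo-1,3-diene, the tethered alkylzinc transmetalates, and reductive elimination forms C10–C11. This is an intramolecular Negishi alkyl–alkenyl coupling, the closest known reactions being intermolecular couplings of alkylzinc halides with 2-halo-1,3-dienes and B-alkyl Suzuki macrocyclisations. The only ring closed is the 14-membered lactone, by end-to-end macrocyclisation through a 15-membered palladacycle. No stereocentre is created: C9 and C14 flank the reacting termini but are not touched, the C7=C8 and C12=C13 geometries are carried through, and C11 itself bears only =CH2. The step needs oxidative addition at C–Br rather than ionisation of the C14 allylic ester (the alkenyl bromide reacts much faster and the fully substituted C13 terminus disfavours an allyl complex) and reductive elimination rather than β-hydride elimination at C10 (wide-bite-angle dppf). It also needs ring closure rather than oligomerisation, which slow addition to high dilution and the two Z-trisubstituted alkenes as turn elements should secure.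

Step 21
Reactants: 32 the protected macrolactone
Product: 33 the C4 alcohol [(3R,4R,5S,7Z,9S,12Z,14S), C5 diol still as acetonide]
Conditions: HF·pyridine, pyridine, THF, 0 °C → rt
Reagents that add atoms: none
Why: Buffered fluoride removes the triethylsilyl ether while the acetal, the allylic lactone and the diene should survive.

Step 22
Reactants: 33 the C4 alcohol
Product: 34 the C4 ketone (β-keto lactone, C5 diol as acetonide)
Conditions: Dess–Martin periodinane, NaHCO3, CH2Cl2, 0 °C → rt
Reagents that add atoms: none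
Why: Dess–Martin oxidation under buffered, non-basic conditions should give the β-keto lactone without enolising C3.

Step 23
Reactants: 34 the acetonide-protected β-keto lactone
Product: 35 (3R,5S,7Z,9S,12Z,14S)-14-ethyl-5-hydroxy-5-(hydroxymethyl)-3,7,9,13-tetramethyl-11-methylidene-1-oxacyclotetradeca-7,12-diene-2,4-dione (target)
Conditions: AcOH/H2O/THF (3:1:1), 40 °C
Reagents that add atoms: none
Why: Mild aqueous acid hydrolyses the isopropylidene acetal of the tertiary/primary diol without base, which should keep C3 and limit acyl transfer to the C5 hydroxyl.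

**Compound list**

1 | 2-bromoprop-2-enal | C=C(Br)C=O | starting material
2 | methyl 2-[bis(2,2,2-trifluoroethoxy)phosphoryl]propanoate | COC(=O)C(C)P(=O)(OCC(F)(F)F)OCC(F)(F)F | starting material
3 | methyl (2Z)-4-bromo-2-methylpenta-2,4-dienoate | COC(=O)/C(C)=C\C(Br)=C | intermediate
4 | (2Z)-4-bromo-2-methylpenta-2,4-dien-1-ol | OC/C(C)=C\C(Br)=C | intermediate
5 | (2Z)-4-bromo-2-methylpenta-2,4-dienal | O=C/C(C)=C\C(Br)=C | intermediate
6 | (3S,4Z)-6-bromo-4-methylhepta-4,6-dien-3-ol | C=C(Br)/C=C(/C)[C@H](CC)O | intermediate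
7 | methyl (2S)-3-hydroxy-2-methylpropanoate | COC(=O)[C@@H](C)CO | starting material
8 | methyl (2S)-3-[(tert-butyldimethylsilyl)oxy]-2-methylpropanoate | COC(=O)[C@@H](C)CO[Si](C)(C)C(C)(C)C | intermediate
9 | (2S)-3-[(tert-butyldimethylsilyl)oxy]-2-methylpropanal | O=C[C@@H](C)CO[Si](C)(C)C(C)(C)C | intermediate
10 | tert-butyl{[(2R,3Z)-4-iodo-2-methylpent-3-en-1-yl]oxy}dimethylsilane | I/C(C)=C\[C@@H](C)CO[Si](C)(C)C(C)(C)C | intermediate
11 | 2-methylidenepropane-1,3-diol | C=C(CO)CO | starting material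
12 | 2-{[(4-methoxybenzyl)oxy]methyl}prop-2-en-1-ol | C=C(CO)COCc1ccc(OC)cc1 | intermediate
13 | [(2R)-2-{[(4-methoxybenzyl)oxy]methyl}oxiran-2-yl]methanol | COc1ccc(COC[C@@]2(CO)CO2)cc1 | intermediate
14 | alkenyllithium from 10 (Li in place of I, geometry retained) | [Li]/C(C)=C\[C@@H](C)CO[Si](C)(C)C(C)(C)C | intermediate
15 | alkenylmagnesium bromide from 14 (geometry retained) | Br[Mg]/C(C)=C\[C@@H](C)CO[Si](C)(C)C(C)(C)C | intermediate
16 | bromomagnesium alkoxide of 13 | COc1ccc(COC[C@@]2(CO[Mg]Br)CO2)cc1 | intermediate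
17 | (2S,4Z,6R)-7-[(tert-butyldimethylsilyl)oxy]-2-{[(4-methoxybenzyl)oxy]methyl}-4,6-dimethylhept-4-ene-1,2-diol | COc1ccc(COC[C@@](O)(CO)C/C(C)=C\[C@@H](C)CO[Si](C)(C)C(C)(C)C)cc1 | intermediate
18 | (4R)-4-{(2Z,4R)-5-[(tert-butyldimethylsilyl)oxy]-2,4-dimethylpent-2-en-1-yl}-4-{[(4-methoxybenzyl)oxy]methyl}-2,2-dimethyl-1,3-dioxolane | COc1ccc(COC[C@@]2(COC(C)(C)O2)C/C(C)=C\[C@@H](C)CO[Si](C)(C)C(C)(C)C)cc1 | intermediate
19 | (2R,3Z)-5-[(4R)-4-{[(4-methoxybenzyl)oxy]methyl}-2,2-dimethyl-1,3-dioxolan-4-yl]-2,4-dimethylpent-3-en-1-ol | COc1ccc(COC[C@@]2(COC(C)(C)O2)C/C(C)=C\[C@@H](C)CO)cc1 | intermediate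
20 | (4R)-4-[(2Z,4R)-5-iodo-2,4-dimethylpent-2-en-1-yl]-4-{[(4-methoxybenzyl)oxy]methyl}-2,2-dimethyl-1,3-dioxolane | COc1ccc(COC[C@@]2(COC(C)(C)O2)C/C(C)=C\[C@@H](C)CI)cc1 | intermediate
21 | {(4R)-4-[(2Z,4R)-5-iodo-2,4-dimethylpent-2-en-1-yl]-2,2-dimethyl-1,3-dioxolan-4-yl}methanol | OC[C@@]1(COC(C)(C)O1)C/C(C)=C\[C@@H](C)CI | intermediate
22 | (4S)-4-[(2Z,4R)-5-iodo-2,4-dimethylpent-2-en-1-yl]-2,2-dimethyl-1,3-dioxolane-4-carbaldehyde | O=C[C@@]1(COC(C)(C)O1)C/C(C)=C\[C@@H](C)CI | intermediate
23 | (4R)-4-benzyl-3-propanoyl-1,3-oxazolidin-2-one | CCC(=O)N1[C@H](Cc2ccccc2)COC1=O | starting material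
24 | (Z)-dibutylboron enolate of 23 | C/C=C(\OB(CCCC)CCCC)N1[C@H](Cc2ccccc2)COC1=O | intermediate
25 | (4R)-4-benzyl-3-[(2R,3R)-3-hydroxy-3-{(4S)-4-[(2Z,4R)-5-iodo-2,4-dimethylpent-2-en-1-yl]-2,2-dimethyl-1,3-dioxolan-4-yl}-2-methylpropanoyl]-1,3-oxazolidin-2-one | O=C(N1[C@H](Cc2ccccc2)COC1=O)[C@H](C)[C@@H](O)[C@@]3(COC(C)(C)O3)C/C(C)=C\[C@@H](C)CI | intermediate
26 | triethylsilyl ether of 25 at the C3 hydroxyl of the acyl chain (C4 of the target) | O=C(N1[C@H](Cc2ccccc2)COC1=O)[C@H](C)[C@@H](O[Si](CC)(CC)CC)[C@@]3(COC(C)(C)O3)C/C(C)=C\[C@@H](C)CI | intermediate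
27 | peroxy acid corresponding to 28 | OOC(=O)[C@H](C)[C@@H](O[Si](CC)(CC)CC)[C@@]1(COC(C)(C)O1)C/C(C)=C\[C@@H](C)CI | intermediate
28 | (2R,3R)-3-{(4S)-4-[(2Z,4R)-5-iodo-2,4-dimethylpent-2-en-1-yl]-2,2-dimethyl-1,3-dioxolan-4-yl}-2-methyl-3-[(triethylsilyl)oxy]propanoic acid | OC(=O)[C@H](C)[C@@H](O[Si](CC)(CC)CC)[C@@]1(COC(C)(C)O1)C/C(C)=C\[C@@H](C)CI | intermediate
29 | mixed anhydride of 28 with 2,4,6-trichlorobenzoic acid | O=C(OC(=O)[C@H](C)[C@@H](O[Si](CC)(CC)CC)[C@@]1(COC(C)(C)O1)C/C(C)=C\[C@@H](C)CI)c1c(Cl)cc(Cl)cc1Cl | intermediate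
30 | (3S,4Z)-6-bromo-4-methylhepta-4,6-dien-3-yl (2R,3R)-3-{(4S)-4-[(2Z,4R)-5-iodo-2,4-dimethylpent-2-en-1-yl]-2,2-dimethyl-1,3-dioxolan-4-yl}-2-methyl-3-[(triethylsilyl)oxy]propanoate | C=C(Br)/C=C(/C)[C@H](CC)OC(=O)[C@H](C)[C@@H](O[Si](CC)(CC)CC)[C@@]1(COC(C)(C)O1)C/C(C)=C\[C@@H](C)CI | intermediate
31 | alkylzinc iodide from 30 (ZnI in place of I at C10) | C=C(Br)/C=C(/C)[C@H](CC)OC(=O)[C@H](C)[C@@H](O[Si](CC)(CC)CC)[C@@]1(COC(C)(C)O1)C/C(C)=C\[C@@H](C)C[Zn]I | intermediate
32 | 14-membered lactone, (3R,4R,5S,7Z,9S,12Z,14S), 4-OSiEt3, C5 diol as isopropylidene acetal, 11-methylidene | C=C1/C=C(/C)[C@H](CC)OC(=O)[C@H](C)[C@@H](O[Si](CC)(CC)CC)[C@@]2(COC(C)(C)O2)C/C(C)=C\[C@@H](C)C1 | intermediate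
33 | 14-membered lactone, (3R,4R,5S,7Z,9S,12Z,14S), 4-hydroxy, C5 diol as isopropylidene acetal | C=C1/C=C(/C)[C@H](CC)OC(=O)[C@H](C)[C@@H](O)[C@@]2(COC(C)(C)O2)C/C(C)=C\[C@@H](C)C1 | intermediate
34 | 14-membered β-keto lactone, (3R,5S,7Z,9S,12Z,14S), C5 diol as isopropylidene acetal | C=C1/C=C(/C)[C@H](CC)OC(=O)[C@H](C)C(=O)[C@@]2(COC(C)(C)O2)C/C(C)=C\[C@@H](C)C1 | intermediate
35 | (3R,5S,7Z,9S,12Z,14S)-14-ethyl-5-hydroxy-5-(hydroxymethyl)-3,7,9,13-tetramethyl-11-methylidene-1-oxacyclotetradeca-7,12-diene-2,4-dione | C=C1/C=C(/C)[C@H](CC)OC(=O)[C@H](C)C(=O)[C@@](O)(CO)C/C(C)=C\[C@@H](C)C1 | target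

**Step count and risks**

Total step count: 23. Longest linear sequence: 17 steps (steps 5–7, 10–23).

Steps most likely to fail:

Step 20. The tethered alkylzinc may be protonated or may couple between molecules (oligomerisation) faster than the 14-membered ring closes. The fallback makes C10–C11 between two molecules and closes the ring at O1–C2 instead. It sets out from 26 and 6. Zinc insertion (Zn, LiCl, THF) into 26 gives the alkylzinc iodide F1, which is coupled with the bromodienol 6 under PdCl2(dppf) catalysis to give the hydroxy imide F2. LiOH/H2O2 then gives, through the peroxy acid F3 and sulfite reduction, the seco hydroxy acid F4. Yamaguchi macrolactonisation through the mixed anhydride F5 (slow addition to DMAP in toluene at high dilution) comes back to the route at 32.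

Step 18. The hindered imide may be attacked at the ring carbonyl of the oxazolidinone or hydrolyse slowly, and the primary iodide may be displaced by hydroperoxide. The fallback removes the auxiliary by reduction and rebuilds the acid by oxidation. It sets out from 26: LiBH4/MeOH in THF at 0 °C gives the primary alcohol F6, Dess–Martin oxidation gives the aldehyde F7, and Pinnick oxidation (NaClO2, NaH2PO4, 2-methylbut-2-ene) comes back to the route at 28.

Step 23. Acidic hydrolysis next to the β-keto lactone may cause acyl transfer from O1 to the freed C5 hydroxyl with ring opening, or epimerisation at C3. The fallback removes the acetonide before the ketone exists and ends with a fluoride step. It sets out from 33: AcOH/H2O/THF gives the triol F8, selective silylation of the primary hydroxyl (Et3SiCl, imidazole) gives the mono-silyl ether F9, and Parikh–Doering oxidation (SO3·pyridine, DMSO, i-Pr2NEt) of the C4 alcohol gives the keto silyl ether F10 (this oxidant is chosen because it does not cleave the C4/C5 diol). Buffered HF·pyridine then comes back to the route at 35.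

Further compounds

F1 | step 20 | alkylzinc iodide from 26 | O=C(N1[C@H](Cc2ccccc2)COC1=O)[C@H](C)[C@@H](O[Si](CC)(CC)CC)[C@@]3(COC(C)(C)O3)C/C(C)=C\[C@@H](C)C[Zn]I
F2 | step 20 | hydroxy imide with the C10–C11 bond formed (open chain, free C14 hydroxyl) | O=C(N1[C@H](Cc2ccccc2)COC1=O)[C@H](C)[C@@H](O[Si](CC)(CC)CC)[C@@]3(COC(C)(C)O3)C/C(C)=C\[C@@H](C)CC(=C)/C=C(/C)[C@H](CC)O
F3 | step 20 | peroxy acid corresponding to F4 | OOC(=O)[C@H](C)[C@@H](O[Si](CC)(CC)CC)[C@@]1(COC(C)(C)O1)C/C(C)=C\[C@@H](C)CC(=C)/C=C(/C)[C@H](CC)O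
F4 | step 20 | seco hydroxy acid | OC(=O)[C@H](C)[C@@H](O[Si](CC)(CC)CC)[C@@]1(COC(C)(C)O1)C/C(C)=C\[C@@H](C)CC(=C)/C=C(/C)[C@H](CC)O
F5 | step 20 | mixed anhydride of F4 with 2,4,6-trichlorobenzoic acid | O=C(OC(=O)[C@H](C)[C@@H](O[Si](CC)(CC)CC)[C@@]1(COC(C)(C)O1)C/C(C)=C\[C@@H](C)CC(=C)/C=C(/C)[C@H](CC)O)c1c(Cl)cc(Cl)cc1Cl
F6 | step 18 | primary alcohol from reductive removal of the auxiliary | OC[C@H](C)[C@@H](O[Si](CC)(CC)CC)[C@@]1(COC(C)(C)O1)C/C(C)=C\[C@@H](C)CI
F7 | step 18 | aldehyde corresponding to 28 | O=C[C@H](C)[C@@H](O[Si](CC)(CC)CC)[C@@]1(COC(C)(C)O1)C/C(C)=C\[C@@H](C)CI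
F8 | step 23 | macrocyclic triol (4-hydroxy, 5-hydroxy, 5-hydroxymethyl) | C=C1/C=C(/C)[C@H](CC)OC(=O)[C@H](C)[C@@H](O)[C@@](O)(CO)C/C(C)=C\[C@@H](C)C1
F9 | step 23 | primary triethylsilyl ether of F8 | C=C1/C=C(/C)[C@H](CC)OC(=O)[C@H](C)[C@@H](O)[C@@](O)(CO[Si](CC)(CC)CC)C/C(C)=C\[C@@H](C)C1
F10 | step 23 | C4 ketone of F9 | C=C1/C=C(/C)[C@H](CC)OC(=O)[C@H](C)C(=O)[C@@](O)(CO[Si](CC)(CC)CC)C/C(C)=C\[C@@H](C)C1
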